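The ten-membered carbocycle (germacrane numbering) is closed at C9–C10 by an intramolecular Suzuki–Miyaura coupling between a primary alkylboronate and a (Z)-2-iodoalkene in an open chain. The step exploits the O–C8–C9–C10=C1 array of the ring: the terminal C8=C9 alkene of the precursor is diborated enantioselectively, only the primary C9 boron couples to C10, and the surviving C8 boronate is oxidised in the same flask to the single free hydroxyl, which keeps the C8 angelate and C6 acetate apart. The chain is assembled from geranyl acetate and an anti-selective isopropylallylboration (C6, C7); both epoxides are introduced last from the ring periphery.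

Key step: step 10

Remark on numbering: ring C1 to C10, CH3-14 on C10, CH3-15 on C4, isopropyl on C7, acetate on C6, angelate on C8; the target is the 1,10-cis, 4,5-trans diepoxide, so its precursor is the 1(10)Z,4E-diene.

Assumption: the phosphonite enantiomer in step 9 is the one that gives (R)-1,2-diol-type bis(boronates) from 1-alkenes, and (R)-TRIP in step 7 is taken to direct allyl transfer to the Re face as it does for aryl and alkenyl aldehydes.

Step 1
Reactants: 1 geranyl acetate
Product: 3 (2E)-3-methyl-6-oxohex-2-en-1-yl acetate, via 6,7-epoxygeranyl acetate 2 (not isolated)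
Conditions: mCPBA, CH2Cl2, 0 °C; then H5IO6, THF/Et2O, 0 °C
Reagents that add atoms: mCPBA (3-chloroperoxybenzoic acid), O=C(OO)c1cccc(Cl)c1
Why: Prilezhaev epoxidation should select the electron-rich distal alkene (the allylic acetate alkene is deactivated), and periodic acid cleavage of the epoxide through its diol (glycol cleavage) should give the aldehyde and acetone.

Step 2
Reactants: 3 (2E)-3-methyl-6-oxohex-2-en-1-yl acetate
Product: 4 (2E,6Z)-7-iodo-3-methylocta-2,6-dien-1-yl acetate
Conditions: EtPPh3I, n-BuLi, THF, rt; I2, −78 °C; NaHMDS, −20 °C; then 3, −78 °C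
Reagents that add atoms: ethyltriphenylphosphonium iodide, CC[P+](c1ccccc1)(c1ccccc1)c1ccccc1.[I-]; iodine, II
Why: Stork–Zhao-type Wittig olefination with the α-iodo ylide should give the (Z)-2-iodoalkene under kinetic control (iodine cis to the chain), the acetate being inert at −78 °C.

Step 3
Reactants: 4 (2E,6Z)-7-iodo-3-methylocta-2,6-dien-1-yl acetate
Product: 5 (2E,6Z)-7-iodo-3-methylocta-2,6-dien-1-ol
Conditions: K2CO3 (cat.), MeOH, rt
Reagents that add atoms: none
Why: Base-catalysed transesterification (methanolysis) should remove the allylic acetate without touching the iodoalkene.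

Step 4
Reactants: 5 (2E,6Z)-7-iodo-3-methylocta-2,6-dien-1-ol
Product: 6 (2E,6Z)-7-iodo-3-methylocta-2,6-dienal
Conditions: MnO2, CH2Cl2, rt
Reagents that add atoms: none
Why: Selective allylic oxidation with MnO2 should give the (E)-enal without isomerising either alkene.

Step 5
Reactants: 7 3-methylbut-1-yne
Product: 8 4,4,5,5-tetramethyl-2-[(1E)-3-methylbut-1-en-1-yl]-1,3,2-dioxaborolane
Conditions: pinacolborane, Cp2Zr(H)Cl (5 mol%), Et3N (10 mol%), neat, 60 °C
Reagents that add atoms: pinacolborane, CC1(C)OBOC1(C)C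
Why: Zirconocene-catalysed syn-hydroboration of the terminal alkyne should give the (E)-alkenylboronate regio- and stereoselectively.

Step 6
Reactants: 8 4,4,5,5-tetramethyl-2-[(1E)-3-methylbut-1-en-1-yl]-1,3,2-dioxaborolane
Product: 9 4,4,5,5-tetramethyl-2-[(2E)-4-methylpent-2-en-1-yl]-1,3,2-dioxaborolane
Conditions: BrCH2Cl, n-BuLi, THF, −78 °C to rt
Reagents that add atoms: bromochloromethane, ClCBr
Why: Matteson homologation: the chloromethyllithium ate complex should undergo 1,2-migration of the alkenyl group with retention of the E geometry to give the allylboronate.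

Step 7
Reactants: 6 (2E,6Z)-7-iodo-3-methylocta-2,6-dienal; 9 4,4,5,5-tetramethyl-2-[(2E)-4-methylpent-2-en-1-yl]-1,3,2-dioxaborolane
Product: 11 (3R,4R,5E,9Z)-10-iodo-6-methyl-3-(propan-2-yl)undeca-1,5,9-trien-4-ol, via O-pinacolboryl ether of the alcohol 10 (not isolated)
Conditions: (R)-TRIP (5 mol%), 4 Å MS, toluene, −30 °C; aqueous work-up
Reagents that add atoms: none
Why: Chiral phosphoric acid-catalysed allylboration through a closed chair transition state: the (E)-boronate should place hydroxyl and isopropyl anti (C7), and (R)-TRIP should direct attack to the Re face of the enal to set C6 as R.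

Step 8
Reactants: 11 (3R,4R,5E,9Z)-10-iodo-6-methyl-3-(propan-2-yl)undeca-1,5,9-trien-4-ol
Product: 12 tert-butyl{[(3R,4R,5E,9Z)-10-iodo-6-methyl-3-(propan-2-yl)undeca-1,5,9-trien-4-yl]oxy}dimethylsilane
Conditions: TBSOTf, 2,6-lutidine, CH2Cl2, −78 to 0 °C
Reagents that add atoms: tert-butyldimethylsilyl trifluoromethanesulfonate, CC(C)(C)[Si](C)(C)OS(=O)(=O)C(F)(F)F
Why: Silyl ether formation should protect the hindered allylic C6 hydroxyl so that it stays distinct from the C8 oxygen made later.

Step 9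
Reactants: 12 tert-butyl{[(3R,4R,5E,9Z)-10-iodo-6-methyl-3-(propan-2-yl)undeca-1,5,9-trien-4-yl]oxy}dimethylsilane
Product: 13 tert-butyl{[(2S,3S,4R,5E,9Z)-10-iodo-6-methyl-3-(propan-2-yl)-1,2-bis(4,4,5,5-tetramethyl-1,3,2-dioxaborolan-2-yl)undeca-5,9-dien-4-yl]oxy}dimethylsilane
Conditions: B2pin2, Pt(dba)3 (3 mol%), 3,5-diisopropylphenyl-TADDOL phenylphosphonite (6 mol%), THF, 60 °C
Reagents that add atoms: bis(pinacolato)diboron, CC1(C)OB(OC1(C)C)B1OC(C)(C)C(C)(C)O1
Why: Platinum-catalysed enantioselective syn-diboration (B–B oxidative addition to zerovalent platinum, insertion of the monosubstituted alkene, reductive elimination) should touch only the terminal C8=C9 alkene, the ligand setting C8 by face selection; the catalyst rests as the bis(boryl) platinum complex, so the iodoalkene should survive.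

Step 10
Reactants: 13 tert-butyl{[(2S,3S,4R,5E,9Z)-10-iodo-6-methyl-3-(propan-2-yl)-1,2-bis(4,4,5,5-tetramethyl-1,3,2-dioxaborolan-2-yl)undeca-5,9-dien-4-yl]oxy}dimethylsilane
Product: 15 (1S,3Z,7E,9S,10R)-9-{[tert-butyl(dimethyl)silyl]oxy}-3,7-dimethyl-10-(propan-2-yl)cyclodeca-3,7-dien-1-ol (8-OH, 6-OTBS), via macrocyclic C8 pinacol boronate 14 (not isolated)
Conditions: Pd(OAc)2 (10 mol%), RuPhos (12 mol%), KOH, THF/H2O 10:1, 70 °C, syringe-pump addition to 1 mM; then 30% H2O2, 3 M NaOH, 0 °C to rt
Reagents that add atoms: hydrogen peroxide, OO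
Why: Zerovalent palladium (from Pd(OAc)2 and RuPhos) adds oxidatively into the C10–I bond with retention of the Z geometry, hydroxide turns the vicinal bis(boronate) into an ate complex in which the neighbouring C8 boronate activates the primary C9–B bond for transmetalation, and reductive elimination forms C9–C10. The closest known reaction type is the B-alkyl Suzuki–Miyaura macrocyclisation, here in the diboration/cross-coupling variant in which only the primary boronate of a 1,2-bis(boronate) couples. The ten-membered carbocycle closes by reductive elimination from an eleven-membered palladacycle (endo-type macrocyclisation at the sp2 carbon C10), helped by the cis iodoalkene that turns the chain back towards C9. No stereocentre is created in the coupling; C8, set in step 9, keeps its configuration because the secondary C–B bond does not transmetalate and is then oxidised with retention (1,2-migration from boron to oxygen) to the 8S alcohol. The step needs intramolecular over intermolecular coupling (secured by slow addition at high dilution), primary over secondary boron (intrinsic to these conditions) and cross-coupling over β-hydride elimination (RuPhos). The C6 silyl ether and both trisubstituted alkenes should be inert to aqueous KOH and to alkaline hydrogen peroxide.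

Step 11
Reactants: 15 (1S,3Z,7E,9S,10R)-9-{[tert-butyl(dimethyl)silyl]oxy}-3,7-dimethyl-10-(propan-2-yl)cyclodeca-3,7-dien-1-ol
Product: 16 (1S,3Z,7E,9S,10R)-9-{[tert-butyl(dimethyl)silyl]oxy}-3,7-dimethyl-10-(propan-2-yl)cyclodeca-3,7-dien-1-yl (2Z)-2-methylbut-2-enoate
Conditions: LiHMDS, THF, −78 °C; angelic anhydride, −78 to −20 °C
Reagents that add atoms: angelic anhydride [(2Z)-2-methylbut-2-enoic anhydride], C/C=C(/C)C(=O)OC(=O)/C(C)=C\C
Why: Acylation of the lithium alkoxide with the anhydride at low temperature (nucleophilic acyl substitution) should install the angelate on the only free hydroxyl without Z-to-E isomerisation to the tiglate and without silyl migration.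

Step 12
Reactants: 16 (1S,3Z,7E,9S,10R)-9-{[tert-butyl(dimethyl)silyl]oxy}-3,7-dimethyl-10-(propan-2-yl)cyclodeca-3,7-dien-1-yl (2Z)-2-methylbut-2-enoate
Product: 17 (1S,3Z,7E,9S,10S)-9-hydroxy-3,7-dimethyl-10-(propan-2-yl)cyclodeca-3,7-dien-1-yl (2Z)-2-methylbut-2-enoate
Conditions: HF·pyridine, pyridine, THF, 0 °C to rt
Reagents that add atoms: none
Why: Fluoride-mediated desilylation under buffered, weakly acidic conditions should free the C6 hydroxyl without acyl migration from O8 and without transannular cyclisation of the diene.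

Step 13
Reactants: 17 (1S,3Z,7E,9S,10S)-9-hydroxy-3,7-dimethyl-10-(propan-2-yl)cyclodeca-3,7-dien-1-yl (2Z)-2-methylbut-2-enoate
Product: 18 (1S,3Z,7E,9S,10R)-9-(acetyloxy)-3,7-dimethyl-10-(propan-2-yl)cyclodeca-3,7-dien-1-yl (2Z)-2-methylbut-2-enoate
Conditions: Ac2O, pyridine, DMAP (cat.), CH2Cl2, rt
Reagents that add atoms: acetic anhydride, CC(=O)OC(C)=O
Why: DMAP-catalysed acetylation of the only free hydroxyl (C6) should give the acetate without touching any stereocentre.

Step 14
Reactants: 18 (1S,3Z,7E,9S,10R)-9-(acetyloxy)-3,7-dimethyl-10-(propan-2-yl)cyclodeca-3,7-dien-1-yl (2Z)-2-methylbut-2-enoate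
Product: 19 (1R,4S,5S,6R,7R,8S,10S)-6-acetoxy-1,10:4,5-diepoxygermacran-8-yl (2Z)-2-methylbut-2-enoate (CNP0158257.1)
Conditions: mCPBA (2.5 equiv), NaHCO3, CH2Cl2, 0 °C
Reagents that add atoms: mCPBA (3-chloroperoxybenzoic acid), O=C(OO)c1cccc(Cl)c1
Why: Prilezhaev epoxidation is stereospecific (cis C1=C10 gives the cis epoxide, trans C4=C5 the trans epoxide) and should occur from the ring periphery – at C4=C5 on the face syn to O6 in the allylic-strain-minimised conformer (C6–H eclipsing CH3-15), at C1=C10 on the ring face opposite to the C8 ester – giving 4S,5S and 1R,10S, while the electron-poor angelate alkene is spared.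

Compound list
1 | geranyl acetate [(2E)-3,7-dimethylocta-2,6-dien-1-yl acetate] | CC(C)=CCC/C(C)=C/COC(C)=O | starting material
2 | 6,7-epoxygeranyl acetate (racemic at the epoxide) | CC1(C)OC1CC/C(C)=C/COC(C)=O | intermediate
3 | (2E)-3-methyl-6-oxohex-2-en-1-yl acetate | O=CCC/C(C)=C/COC(C)=O | intermediate
4 | (2E,6Z)-7-iodo-3-methylocta-2,6-dien-1-yl acetate | C/C(I)=C/CC/C(C)=C/COC(C)=O | intermediate
5 | (2E,6Z)-7-iodo-3-methylocta-2,6-dien-1-ol | C/C(I)=C/CC/C(C)=C/CO | intermediate
6 | (2E,6Z)-7-iodo-3-methylocta-2,6-dienal | C/C(I)=C/CC/C(C)=C/C=O | intermediate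
7 | 3-methylbut-1-yne | CC(C)C#C | starting material
8 | 4,4,5,5-tetramethyl-2-[(1E)-3-methylbut-1-en-1-yl]-1,3,2-dioxaborolane | CC(C)/C=C/B1OC(C)(C)C(C)(C)O1 | intermediate
9 | 4,4,5,5-tetramethyl-2-[(2E)-4-methylpent-2-en-1-yl]-1,3,2-dioxaborolane | CC(C)/C=C/CB1OC(C)(C)C(C)(C)O1 | intermediate
10 | 2-{[(3R,4R,5E,9Z)-10-iodo-6-methyl-3-(propan-2-yl)undeca-1,5,9-trien-4-yl]oxy}-4,4,5,5-tetramethyl-1,3,2-dioxaborolane (borate ester of 11) | C=C[C@@H](C(C)C)[C@@H](OB1OC(C)(C)C(C)(C)O1)/C=C(\C)CC/C=C(\I)C | intermediate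
11 | (3R,4R,5E,9Z)-10-iodo-6-methyl-3-(propan-2-yl)undeca-1,5,9-trien-4-ol | C=C[C@@H](C(C)C)[C@@H](O)/C=C(\C)CC/C=C(\I)C | intermediate
12 | tert-butyl{[(3R,4R,5E,9Z)-10-iodo-6-methyl-3-(propan-2-yl)undeca-1,5,9-trien-4-yl]oxy}dimethylsilane | C=C[C@@H](C(C)C)[C@@H](O[Si](C)(C)C(C)(C)C)/C=C(\C)CC/C=C(\I)C | intermediate
13 | tert-butyl{[(2S,3S,4R,5E,9Z)-10-iodo-6-methyl-3-(propan-2-yl)-1,2-bis(4,4,5,5-tetramethyl-1,3,2-dioxaborolan-2-yl)undeca-5,9-dien-4-yl]oxy}dimethylsilane | CC1(C)OB(C[C@H](B2OC(C)(C)C(C)(C)O2)[C@@H](C(C)C)[C@@H](O[Si](C)(C)C(C)(C)C)/C=C(\C)CC/C=C(\I)C)OC1(C)C | intermediate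
14 | 2-[(1S,3Z,7E,9R,10S)-9-{[tert-butyl(dimethyl)silyl]oxy}-3,7-dimethyl-10-(propan-2-yl)cyclodeca-3,7-dien-1-yl]-4,4,5,5-tetramethyl-1,3,2-dioxaborolane (macrocyclic C8 boronate) | CC1(C)OB([C@H]2C/C(C)=C\CC/C(C)=C/[C@H](O[Si](C)(C)C(C)(C)C)[C@@H]2C(C)C)OC1(C)C | intermediate
15 | (1S,3Z,7E,9S,10R)-9-{[tert-butyl(dimethyl)silyl]oxy}-3,7-dimethyl-10-(propan-2-yl)cyclodeca-3,7-dien-1-ol | O[C@H]1C/C(C)=C\CC/C(C)=C/[C@H](O[Si](C)(C)C(C)(C)C)[C@@H]1C(C)C | intermediate
16 | (1S,3Z,7E,9S,10R)-9-{[tert-butyl(dimethyl)silyl]oxy}-3,7-dimethyl-10-(propan-2-yl)cyclodeca-3,7-dien-1-yl (2Z)-2-methylbut-2-enoate | C/C=C(/C)C(=O)O[C@H]1C/C(C)=C\CC/C(C)=C/[C@H](O[Si](C)(C)C(C)(C)C)[C@@H]1C(C)C | intermediate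
17 | (1S,3Z,7E,9S,10S)-9-hydroxy-3,7-dimethyl-10-(propan-2-yl)cyclodeca-3,7-dien-1-yl (2Z)-2-methylbut-2-enoate | C/C=C(/C)C(=O)O[C@H]1C/C(C)=C\CC/C(C)=C/[C@H](O)[C@@H]1C(C)C | intermediate
18 | (1S,3Z,7E,9S,10R)-9-(acetyloxy)-3,7-dimethyl-10-(propan-2-yl)cyclodeca-3,7-dien-1-yl (2Z)-2-methylbut-2-enoate | C/C=C(/C)C(=O)O[C@H]1C/C(C)=C\CC/C(C)=C/[C@H](OC(C)=O)[C@@H]1C(C)C | intermediate
19 | (1R,4S,5S,6R,7R,8S,10S)-6-acetoxy-1,10:4,5-diepoxygermacran-8-yl (2Z)-2-methylbut-2-enoate (CNP0158257.1) | C/C=C(/C)C(=O)O[C@H]1C[C@]2(C)O[C@@H]2CC[C@]2(C)O[C@H]2[C@H](OC(C)=O)[C@@H]1C(C)C | target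

Total step count: 14. Longest linear sequence: 12 steps (steps 1–4 and 7–14); steps 5 and 6 make the allylboronate in a side branch.

Steps most likely to fail, most critical first:

Step 10. Closure of the medium ring is slow, so intermolecular coupling (oligomerisation), protodeboronation or reduction of the iodoalkene may outrun it. The fallback replaces the Suzuki coupling by a reductive cross-electrophile coupling; it sets out from 13 and comes back at 15. Both C–B bonds of 13 are oxidised (NaOH, H2O2) to the 1,2-diol F1. The primary hydroxyl is sulfonylated selectively (TsCl, Et3N, Bu2SnO cat.) to the primary tosylate F2, and K2CO3 in MeOH closes the terminal C8–C9 epoxide F3 with C8 unchanged. Nickel-catalysed reductive coupling of the iodoalkene with the epoxide (NiCl2(dme), 4,4'-di-tert-butyl-2,2'-bipyridine, NaI, Et3N·HCl, Mn, DMPU, high dilution) opens the epoxide at C9 through the iodohydrin, forms the same C9–C10 bond and should give 15 directly.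

Step 9. The alkene is flanked by the branched C7 stereocentre, so facial selection by the catalyst may be overridden (mismatched pair) and the C8 epimer may predominate. The fallback corrects C8 when the ester is made instead of at the diboration; it sets out from 12 and comes back at 16. The epimeric bis(boronate) F4 is taken through the same macrocyclisation, via the epimeric macrocyclic boronate F5, and oxidation to the 8-epi alcohol F6. Mitsunobu esterification with angelic acid (PPh3, DIAD, toluene, 0 °C) then installs the angelate with inversion at C8 and should give 16.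

Step 14. Facial selectivity at the cis C1=C10 alkene may be poor (attack syn to the C8 ester), or the first-formed monoepoxide may undergo acid-induced transannular cyclisation. The fallback builds the 1,10-epoxide in two steps with net delivery of oxygen to the opposite face; it sets out from 18 and comes back at 19. NBS in aqueous THF converts the more nucleophilic C1=C10 alkene into the bromohydrin F7 (bromonium on the exposed face, water at the tertiary C10 from the other side). Cs2CO3 in MeCN closes the 1,10-epoxy 4-ene F8 by backside displacement at C1, and buffered mCPBA then epoxidises C4=C5 to give 19.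

Further compounds
F1 | step 10 | 1,2-diol from 13 (both C–B bonds replaced by OH with retention; 6-OTBS, iodoalkene intact) | OC[C@H](O)[C@@H](C(C)C)[C@@H](O[Si](C)(C)C(C)(C)C)/C=C(\C)CC/C=C(\I)C
F2 | step 10 | primary (C9) tosylate of F1 | Cc1ccc(cc1)S(=O)(=O)OC[C@H](O)[C@@H](C(C)C)[C@@H](O[Si](C)(C)C(C)(C)C)/C=C(\C)CC/C=C(\I)C
F3 | step 10 | terminal C8–C9 epoxide from F2 | C1O[C@@H]1[C@@H](C(C)C)[C@@H](O[Si](C)(C)C(C)(C)C)/C=C(\C)CC/C=C(\I)C
F4 | step 9 | C8 epimer of bis(boronate) 13 | CC1(C)OB(C[C@@H](B2OC(C)(C)C(C)(C)O2)[C@@H](C(C)C)[C@@H](O[Si](C)(C)C(C)(C)C)/C=C(\C)CC/C=C(\I)C)OC1(C)C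
F5 | step 9 | C8 epimer of macrocyclic boronate 14 | CC1(C)OB([C@@H]2C/C(C)=C\CC/C(C)=C/[C@H](O[Si](C)(C)C(C)(C)C)[C@@H]2C(C)C)OC1(C)C
F6 | step 9 | C8 epimer of macrocyclic alcohol 15 | O[C@@H]1C/C(C)=C\CC/C(C)=C/[C@H](O[Si](C)(C)C(C)(C)C)[C@@H]1C(C)C
F7 | step 14 | bromohydrin of 18 at C1=C10 (10-OH, 1-Br, anti) | C/C=C(/C)C(=O)O[C@H]1C[C@](C)(O)[C@@H](Br)CC/C(C)=C/[C@H](OC(C)=O)[C@@H]1C(C)C
F8 | step 14 | 1,10-epoxy 4-ene (1R,10S epoxide; 6-OAc, 8-angelate) | C/C=C(/C)C(=O)O[C@H]1C[C@]2(C)O[C@@H]2CC/C(C)=C/[C@H](OC(C)=O)[C@@H]1C(C)C
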